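**Plan**

- Azulene numbering is used. Ring A is C1, C2, C3, C3a, C8a. Ring B is C3a, C4 to C8, C8a. The cuts, in order, are: aryl silyl ether; C8=O (allylic oxidation of a C6-H/C7=C8 alkene); C4–O acyl bond; C4–H (ketone reduction); C3–C3a (aldol); C3–isopropyl; C6–CH3; C7 (one-carbon ring enlargement); C8a–C1 (Michael addition).
- Enabling feature: the tertiary carbinol C3 of ring A lies β to the C4 oxygen of ring B through the fusion carbon C3a. At the C4-ketone level, C3–C3a is therefore an aldol bond between C3a and an isopropyl ketone tethered to C8a by C1–C2.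
- Forward order: a purchased six-membered ketal ketone receives the C1–C3 chain and is enlarged to ring B. Ring A closes last by the aldol, and the vanillate is joined afterwards.
- During the aldol, C8 is an alkene carbon and not the enone carbonyl. With C6=C7–C8=O in place, C5-H2 would be a vinylogous 1,3-dicarbonyl position that captures the base and lets the alkene drift towards C4. The enone is therefore installed only once C4 is an ester.
- Stereochemistry: C8a comes from (S)-1-phenylethylamine in an imine Michael addition. C3a and C3 are set by equilibration against C8a. C4 is set by hydride attack anti to the angular methyl. C6 is a transient centre that is erased in step 14.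

Key step: step 10

Remark: from step 7 to step 13 the compounds are carried as mixtures of C6 epimers (C10 in spiro numbering) and drawn without a descriptor there. Both epimers converge in step 14. The enantiomeric purity set in step 2 is to be checked at 6 and, if needed, raised by crystallisation of a later solid intermediate.

**Step 1**
Reactants: 1 7-methyl-1,4-dioxaspiro[4.5]decan-8-one (racemic); 2 (S)-1-phenylethylamine
Product: 3 (1S)-N-(7-methyl-1,4-dioxaspiro[4.5]decan-8-ylidene)-1-phenylethanamine (C7 epimers)
Conditions: TsOH·H2O (cat.), toluene, Dean–Stark, reflux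
Reagents that add atoms: none
Why: Acid-catalysed ketimine condensation with azeotropic removal of water should give the imine, which equilibrates with its secondary enamine tautomers, and the dioxolane is inert in the absence of water.

**Step 2**
Reactants: 3 the imine; 4 acrylonitrile
Product: 6 3-[(7S)-7-methyl-8-oxo-1,4-dioxaspiro[4.5]decan-7-yl]propanenitrile, via Michael adduct imine 5 (not isolated)
Conditions: acrylonitrile, THF, 60 °C; then 20 % aq AcOH, 23 °C
Reagents that add atoms: water, O
Why: In this d'Angelo asymmetric Michael addition the more substituted enamine tautomer adds to the acceptor through a compact aza-ene-like chair on the face anti to the auxiliary phenyl group, which sets C8a (spiro C7) as S from either epimer of 3, and dilute acetic acid then hydrolyses the imine but not the ketal.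

**Step 3**
Reactants: 6 the keto nitrile
Product: 8 3-[(7S)-7-methyl-8-(trimethylsilyloxy)-1,4-dioxaspiro[4.5]dec-8-en-7-yl]propanenitrile, via lithium enolate 7 (not isolated)
Conditions: LiN(i-Pr)2 (LDA), THF, −78 °C; Me3SiCl, −78 → 0 °C
Reagents that add atoms: chlorotrimethylsilane, C[Si](C)(C)Cl
Why: Kinetic enolisation followed by O-silylation can only run towards C6, because C8a is quaternary and the nitrile α-hydrogens are much less acidic, so a single silyl enol ether should form.

**Step 4**
Reactants: 8 the silyl enol ether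
Product: 9 3-[(2S)-2-methyl-1-(trimethylsilyloxy)spiro[bicyclo[4.1.0]heptane-4,2'-[1,3]dioxolan]-2-yl]propanenitrile (cis-fused cyclopropane, both faces)
Conditions: Et2Zn, CH2I2, CH2Cl2, 0 → 23 °C
Reagents that add atoms: diiodomethane, ICI
Why: The Furukawa-modified Simmons–Smith cyclopropanation is fastest on electron-rich enol ethers and this is the only alkene present, while the facial outcome is irrelevant because C8 and C6 lose their configuration in steps 5 and 6.

**Step 5**
Reactants: 9 the siloxycyclopropane
Product: 10 3-[(7S)-10-chloro-7-methyl-8-oxo-1,4-dioxaspiro[4.6]undecan-7-yl]propanenitrile (C10 epimers)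
Conditions: FeCl3, pyridine, DMF, 0 → 23 °C
Reagents that add atoms: FeCl3 (iron trichloride), Cl[Fe](Cl)Cl
Why: In this Saegusa ring enlargement, one-electron oxidation gives a cyclopropyloxy radical whose internal C8–C6 bond cleaves to the ring-enlarged secondary C6 radical, which abstracts chlorine, and the pyridine-buffered DMF medium is chosen to spare the dioxolane.

**Step 6**
Reactants: 10 the β-chloro ketone
Product: 11 3-[(7S)-7-methyl-8-oxo-1,4-dioxaspiro[4.6]undec-9-en-7-yl]propanenitrile
Conditions: NaOAc, MeOH, reflux
Reagents that add atoms: none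
Why: E1cB dehydrochlorination through the only possible enolate (C7) should give the C6=C7 cycloheptenone.

**Step 7**
Reactants: 11 the cycloheptenone
Product: 13 (7S)-7-(2-cyanoethyl)-7,10-dimethyl-1,4-dioxaspiro[4.6]undec-8-en-8-yl trifluoromethanesulfonate, via C6-methyl lithium enolate 12 (not isolated)
Conditions: Me2CuLi (CuI, MeLi), Et2O, −78 → −30 °C; then PhNTf2, THF–DMPU, −30 → 23 °C
Reagents that add atoms: Me2CuLi (lithium dimethylcuprate), [Li+].C[Cu-]C; N-phenylbis(trifluoromethanesulfonimide), O=S(=O)(N(c1ccccc1)S(=O)(=O)C(F)(F)F)C(F)(F)F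
Why: Gilman conjugate addition places the methyl group on C6 and the regiodefined enolate is trapped on oxygen as the vinyl triflate, with the nitrile and ketal inert and the C6 configuration of no consequence.

**Step 8**
Reactants: 13 the vinyl triflate
Product: 14 3-[(7S)-7,10-dimethyl-1,4-dioxaspiro[4.6]undec-8-en-7-yl]propanenitrile
Conditions: Pd(OAc)2 (cat.), PPh3, HCO2H, n-Bu3N, DMF, 60 °C
Reagents that add atoms: none
Why: Palladium-catalysed formate reduction of a vinyl triflate (oxidative addition to zerovalent palladium, formate exchange, decarboxylation, reductive elimination) replaces OTf by H and leaves the alkene at C7=C8.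

**Step 9**
Reactants: 14 the alkene nitrile
Product: 16 (6S)-3,6-dimethyl-6-(4-methyl-3-oxopentyl)cyclohept-4-en-1-one, via magnesium ketiminate 15 (not isolated)
Conditions: i-PrMgCl, CuBr·SMe2 (cat.), THF, 50 °C; then 1 M HCl, THF, 23 °C
Reagents that add atoms: isopropylmagnesium chloride, CC(C)[Mg]Cl; water, O
Why: Copper-catalysed Grignard addition to a nitrile stops at the ketiminate because no carbonyl group is present, and one aqueous acid treatment hydrolyses both the ketimine and the dioxolane to release the C3 and C4 ketones together.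

**Step 10**
Reactants: 16 the 1,6-diketone
Product: 17 (3R,3aR,8aR)-3-hydroxy-6,8a-dimethyl-3-(propan-2-yl)-2,3,3a,5,6,8a-hexahydroazulen-4(1H)-one (trans-fused, C3–OH cis to the angular methyl)
Conditions: KOt-Bu (0.2 equiv), t-BuOH–THF, 0 → 23 °C; AcOH quench
Reagents that add atoms: none
Why: tert-Butoxide reversibly deprotonates the C4 ketone at C3a, the enolate carbon adds to the tethered isopropyl ketone to make C3–C3a, and proton exchange with t-BuOH releases the neutral ketol and the base, so aldol, retro-aldol and C3a epimerisation all stay open (base-mediated intramolecular aldol addition of a 1,6-diketone, the known cyclopentannulation type). Ring A closes in the 5-(enolexo)-exo-trig mode, assisted by the quaternary C8a in the tether. C3a is controlled by equilibration through the enolate, and the trans junction with C3a–H anti to the angular methyl is expected to be the low-energy fusion of this hydroazulenone. C3 is controlled by retro-aldol/aldol equilibration, the favoured epimer placing the isopropyl group trans to the vicinal C4 arm and the hydroxyl cis to it, where it hydrogen-bonds to the C4 carbonyl. The step needs site selectivity and no dehydration: C5 could only close a bridged seven-membered ring, addition of the C2 enolate to C4 gives a more strained bicyclo[4.2.1]nonane that cannot dehydrate and should revert, and catalytic base at or below room temperature keeps E1cB loss of water slow. Because ring B carries only the isolated C7=C8 alkene (γ,δ to C4) and no C8 carbonyl, there is no doubly activated C5–H, no C7 enolate and no alkene migration to drain the equilibrium.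

**Step 11**
Reactants: 17 the ketol
Product: 18 (3R,3aS,4R,8aR)-6,8a-dimethyl-3-(propan-2-yl)-1,2,3,3a,4,5,6,8a-octahydroazulene-3,4-diol
Conditions: NaBH4, CeCl3·7H2O, MeOH, −78 → −40 °C
Reagents that add atoms: none
Why: In this Luche-type reduction of the only carbonyl group, the axial trajectory on the β face runs into the angular methyl (1,3-diaxial), so external hydride should attack the cerium-bridged C3–O/C4=O chelate from the α face (the side of C3a–H) through a chair-like array, giving the C4 alcohol cis to the C3 hydroxyl, while the cold, weakly basic medium suppresses retro-aldol.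

**Step 12**
Reactants: 19 vanillic acid
Product: 21 4-[(tert-butyldimethylsilyl)oxy]-3-methoxybenzoic acid, via bis-silylated vanillate 20 (not isolated)
Conditions: t-BuMe2SiCl, imidazole, DMF, 23 °C; then THF–AcOH–H2O, 23 °C
Reagents that add atoms: tert-butyldimethylsilyl chloride, CC(C)(C)[Si](C)(C)Cl
Why: Exhaustive silylation followed by selective hydrolysis exploits the much greater lability of a silyl ester compared with an aryl silyl ether.

**Step 13**
Reactants: 18 the diol; 21 the protected acid
Product: 22 (3R,3aS,4R,8aR)-3-hydroxy-6,8a-dimethyl-3-(propan-2-yl)-1,2,3,3a,4,5,6,8a-octahydroazulen-4-yl 4-[(tert-butyldimethylsilyl)oxy]-3-methoxybenzoate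
Conditions: DCC, DMAP, CH2Cl2, 23 → 40 °C
Reagents that add atoms: none
Why: Steglich esterification acylates the secondary C4 hydroxyl with retention, and the tertiary C3 hydroxyl is too hindered to compete.

**Step 14**
Reactants: 22 the alkene ester
Product: 23 (3R,3aS,4R,8aS)-3-hydroxy-6,8a-dimethyl-8-oxo-3-(propan-2-yl)-1,2,3,3a,4,5,8,8a-octahydroazulen-4-yl 4-[(tert-butyldimethylsilyl)oxy]-3-methoxybenzoate
Conditions: CrO3, 3,5-dimethylpyrazole, CH2Cl2, −20 °C
Reagents that add atoms: CrO3 (chromium trioxide), O=[Cr](=O)=O
Why: In this chromium trioxide–dimethylpyrazole allylic oxidation the only allylic hydrogen is C6–H (C8a is quaternary), a chromate ester formed at tertiary C6 can only relay by [3,3] shift to C8 as in the Babler–Dauben transposition, and only the secondary C8 ester can collapse to a ketone, so the C6=C7–C8=O enone should result and both C6 epimers converge.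

**Step 15**
Reactants: 23 the silyl-protected enone ester
Product: 24 (3R,3aS,4R,8aS)-3-hydroxy-6,8a-dimethyl-8-oxo-3-(propan-2-yl)-1,2,3,3a,4,5,8,8a-octahydroazulen-4-yl 4-hydroxy-3-methoxybenzoate (target)
Conditions: HF·pyridine, pyridine, THF, 0 °C
Reagents that add atoms: none
Why: Fluoride-driven cleavage of the aryl silyl ether in a non-basic medium avoids C5 deprotonation and vinylogous E1cB loss of the C4 carboxylate.

**Compound list**

1 | 7-methyl-1,4-dioxaspiro[4.5]decan-8-one (racemic) | CC1CC2(CCC1=O)OCCO2 | starting material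
2 | (S)-1-phenylethylamine | C[C@H](N)c1ccccc1 | starting material
3 | (1S)-N-(7-methyl-1,4-dioxaspiro[4.5]decan-8-ylidene)-1-phenylethanamine | CC1CC2(CCC1=N[C@@H](C)c1ccccc1)OCCO2 | intermediate
4 | acrylonitrile | C=CC#N | starting material
5 | (1S)-N-[(7S)-7-(2-cyanoethyl)-7-methyl-1,4-dioxaspiro[4.5]decan-8-ylidene]-1-phenylethanamine | C[C@]1(CCC#N)CC2(CCC1=N[C@@H](C)c1ccccc1)OCCO2 | intermediate
6 | 3-[(7S)-7-methyl-8-oxo-1,4-dioxaspiro[4.5]decan-7-yl]propanenitrile | C[C@]1(CCC#N)CC2(CCC1=O)OCCO2 | intermediate
7 | lithium (7S)-7-(2-cyanoethyl)-7-methyl-1,4-dioxaspiro[4.5]dec-8-en-8-olate | C[C@]1(CCC#N)CC2(CC=C1[O-])OCCO2.[Li+] | intermediate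
8 | 3-[(7S)-7-methyl-8-(trimethylsilyloxy)-1,4-dioxaspiro[4.5]dec-8-en-7-yl]propanenitrile | C[C@]1(CCC#N)CC2(CC=C1O[Si](C)(C)C)OCCO2 | intermediate
9 | 3-[(2S)-2-methyl-1-(trimethylsilyloxy)spiro[bicyclo[4.1.0]heptane-4,2'-[1,3]dioxolan]-2-yl]propanenitrile | C[C@]1(CCC#N)CC2(CC3CC31O[Si](C)(C)C)OCCO2 | intermediate
10 | 3-[(7S)-10-chloro-7-methyl-8-oxo-1,4-dioxaspiro[4.6]undecan-7-yl]propanenitrile | C[C@]1(CCC#N)CC2(CC(Cl)CC1=O)OCCO2 | intermediate
11 | 3-[(7S)-7-methyl-8-oxo-1,4-dioxaspiro[4.6]undec-9-en-7-yl]propanenitrile | C[C@]1(CCC#N)CC2(CC=CC1=O)OCCO2 | intermediate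
12 | lithium (7S)-7-(2-cyanoethyl)-7,10-dimethyl-1,4-dioxaspiro[4.6]undec-8-en-8-olate | C[C@]1(CCC#N)CC2(CC(C)C=C1[O-])OCCO2.[Li+] | intermediate
13 | (7S)-7-(2-cyanoethyl)-7,10-dimethyl-1,4-dioxaspiro[4.6]undec-8-en-8-yl trifluoromethanesulfonate | C[C@]1(CCC#N)CC2(CC(C)C=C1OS(=O)(=O)C(F)(F)F)OCCO2 | intermediate
14 | 3-[(7S)-7,10-dimethyl-1,4-dioxaspiro[4.6]undec-8-en-7-yl]propanenitrile | C[C@]1(CCC#N)CC2(CC(C)C=C1)OCCO2 | intermediate
15 | chloromagnesium ketiminate of 1-[(7S)-7,10-dimethyl-1,4-dioxaspiro[4.6]undec-8-en-7-yl]-4-methylpentan-3-one | CC(C)C(=N[Mg]Cl)CC[C@@]1(C)CC2(CC(C)C=C1)OCCO2 | intermediate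
16 | (6S)-3,6-dimethyl-6-(4-methyl-3-oxopentyl)cyclohept-4-en-1-one | CC(C)C(=O)CC[C@@]1(C)CC(=O)CC(C)C=C1 | intermediate
17 | (3R,3aR,8aR)-3-hydroxy-6,8a-dimethyl-3-(propan-2-yl)-2,3,3a,5,6,8a-hexahydroazulen-4(1H)-one | O=C2CC(C)C=C[C@@]3(C)CC[C@@](O)(C(C)C)[C@H]23 | intermediate
18 | (3R,3aS,4R,8aR)-6,8a-dimethyl-3-(propan-2-yl)-1,2,3,3a,4,5,6,8a-octahydroazulene-3,4-diol | O[C@@H]2CC(C)C=C[C@@]3(C)CC[C@@](O)(C(C)C)[C@H]23 | intermediate
19 | vanillic acid | COc1cc(C(=O)O)ccc1O | starting material
20 | tert-butyldimethylsilyl 4-[(tert-butyldimethylsilyl)oxy]-3-methoxybenzoate | COc1cc(C(=O)O[Si](C)(C)C(C)(C)C)ccc1O[Si](C)(C)C(C)(C)C | intermediate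
21 | 4-[(tert-butyldimethylsilyl)oxy]-3-methoxybenzoic acid | COc1cc(C(=O)O)ccc1O[Si](C)(C)C(C)(C)C | intermediate
22 | (3R,3aS,4R,8aR)-3-hydroxy-6,8a-dimethyl-3-(propan-2-yl)-1,2,3,3a,4,5,6,8a-octahydroazulen-4-yl 4-[(tert-butyldimethylsilyl)oxy]-3-methoxybenzoate | COc1cc(C(=O)O[C@@H]2CC(C)C=C[C@@]3(C)CC[C@@](O)(C(C)C)[C@H]23)ccc1O[Si](C)(C)C(C)(C)C | intermediate
23 | (3R,3aS,4R,8aS)-3-hydroxy-6,8a-dimethyl-8-oxo-3-(propan-2-yl)-1,2,3,3a,4,5,8,8a-octahydroazulen-4-yl 4-[(tert-butyldimethylsilyl)oxy]-3-methoxybenzoate | COc1cc(C(=O)O[C@@H]2CC(C)=CC(=O)[C@@]3(C)CC[C@@](O)(C(C)C)[C@H]23)ccc1O[Si](C)(C)C(C)(C)C | intermediate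
24 | (3R,3aS,4R,8aS)-3-hydroxy-6,8a-dimethyl-8-oxo-3-(propan-2-yl)-1,2,3,3a,4,5,8,8a-octahydroazulen-4-yl 4-hydroxy-3-methoxybenzoate | COc1cc(C(=O)O[C@@H]2CC(C)=CC(=O)[C@@]3(C)CC[C@@](O)(C(C)C)[C@H]23)ccc1O | target

Total step count: 15. Longest linear sequence: 14 (steps 1–11 and 13–15).

**Steps most likely to fail**

**Step 10.** The equilibrium may not settle on the wanted diastereomer. It could be diverted by competition from the cis junction, from the bridged C2-to-C4 closure or from the open diketone, or it may leak away by dehydration.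
- The fallback sets out from 16 and fixes C3 by a directed epoxidation instead of by equilibration.
- Heating 16 with NaOMe in MeOH pushes every reversible adduct through the only one that can lose water, giving the conjugated bicyclic enone F1.
- Luche reduction from the face opposite the angular methyl gives the allylic alcohol F2.
- VO(acac)2/t-BuOOH epoxidation directed by the C4 hydroxyl gives the syn epoxy alcohol F3.
- Dess–Martin oxidation gives the epoxy ketone F4.
- SmI2 in THF–MeOH at −90 °C cleaves the C3a–O bond, and protonation of the samarium enolate anti to the angular methyl rejoins the route at 17.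

**Step 14.** Hydrogen abstraction at the hindered tertiary allylic position may be slow. Oxygen may stay at C6 without relay to C8, or epoxidation of the alkene may compete.
- The fallback sets out from 22 and uses a pericyclic oxygenation.
- In the Schenck ene reaction with singlet oxygen (O2, tetraphenylporphyrin, visible light, CH2Cl2), C6–H is the only allylic hydrogen. Oxygen must therefore bond to C8 while the alkene moves to C6=C7, giving the allylic hydroperoxide F5.
- Kornblum–DeLaMare-type dehydration with Ac2O/pyridine rejoins the route at 23.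

**Step 11.** Facial selectivity of hydride delivery may be poor, because the α face carries the C3 isopropyl group. Retro-aldol may also intervene before reduction.
- The fallback sets out from 17 and deliberately makes the other epimer.
- Evans–Saksena reduction with Me4NBH(OAc)3 in MeCN–AcOH delivers hydride intramolecularly from the C3–O–B unit on the β face, giving the C4-epimeric diol F6.
- Mitsunobu esterification of F6 with 21 (PPh3, DIAD, toluene) inverts C4 and rejoins the route at 22.

**Further compounds**

F1 | step 10 | (8aR)-6,8a-dimethyl-3-(propan-2-yl)-2,5,6,8a-tetrahydroazulen-4(1H)-one | O=C2CC(C)C=C[C@@]3(C)CCC(C(C)C)=C23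
F2 | step 10 | (4R,8aR)-6,8a-dimethyl-3-(propan-2-yl)-1,2,4,5,6,8a-hexahydroazulen-4-ol | O[C@@H]2CC(C)C=C[C@@]3(C)CCC(C(C)C)=C23
F3 | step 10 | 3,3a-epoxide of F2, oxirane oxygen cis to the C4 hydroxyl and the angular methyl | O[C@@H]2CC(C)C=C[C@@]3(C)CC[C@]4(C(C)C)O[C@]234
F4 | step 10 | 3,3a-epoxy-4-ketone derived from F3 | O=C2CC(C)C=C[C@@]3(C)CC[C@]4(C(C)C)O[C@]234
F5 | step 14 | C8 allylic hydroperoxide of 22 with the alkene at C6=C7 (C8 epimers) | COc1cc(C(=O)O[C@@H]2CC(C)=CC(OO)[C@@]3(C)CC[C@@](O)(C(C)C)[C@H]23)ccc1O[Si](C)(C)C(C)(C)C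
F6 | step 11 | (3R,3aS,4S,8aR)-6,8a-dimethyl-3-(propan-2-yl)-1,2,3,3a,4,5,6,8a-octahydroazulene-3,4-diol | O[C@H]2CC(C)C=C[C@@]3(C)CC[C@@](O)(C(C)C)[C@H]23
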